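**Plan**

1. The target is the achiral 33-membered lactone oxacyclotritriacontan-2-one, numbered along the acyl chain (C1 = carbonyl carbon, C32 = oxygen-bearing carbon). Its four contiguous ring methylenes C17–C20 can be carried as a conjugated 1,3-diyne whose central C18–C19 bond links two acetylide carbons of the same polarity, which is what lets the ring be closed by oxidative alkyne coupling.
2. Retrosynthetic cuts, in order: the C17–C20 methylenes back to the diyne; the C18–C19 sp–sp bond (opens the ring); the ester C1–O bond; the C20–C21 bond (acetylide alkylation).
3. Forward: C20–C21 is made first (a C14 alkynol from a C12 bromo alcohol and acetylide), the chain is joined at the ester, the single ring arises in the diyne macrocyclisation, and hydrogenation finishes the route.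
4. Stereochemistry: none to set. The target has no stereocentre or double bond; the only stereocentre met on the way (the THP acetal carbon) is racemic and is removed.

Key step: step 5

Remark: 17-octadecynoic acid, 12-bromododecan-1-ol and lithium acetylide ethylenediamine complex are taken as purchasable materials.

**Step 1**
Reactants: 1 12-bromododecan-1-ol; 2 3,4-dihydro-2H-pyran
Product: 3 2-[(12-bromododecyl)oxy]oxane (THP ether, racemic at the acetal carbon)
Conditions: PPTS (cat.), CH2Cl2, rt
Reagents that add atoms: 3,4-dihydro-2H-pyran (2), C1=COCCC1
Why: Acid-catalysed addition of the primary alcohol to the enol ether (tetrahydropyranylation) masks the hydroxyl as a base-stable acetal, so the acetylide of step 2 is neither quenched nor diverted into ether formation; the acetal carbon arises racemic and is removed in step 3.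

**Step 2**
Reactants: 3 2-[(12-bromododecyl)oxy]oxane; 4 lithium acetylide ethylenediamine complex
Product: 5 2-(tetradec-13-yn-1-yloxy)oxane (racemic)
Conditions: LiC≡CH·H2N(CH2)2NH2 (excess), DMSO, 10 °C to rt
Reagents that add atoms: lithium acetylide ethylenediamine complex (4), [Li+].[C-]#C.NCCN
Why: SN2 alkylation of the acetylide anion by the unhindered primary bromide in dipolar aprotic DMSO should form the C20–C21 bond and install the terminal alkyne, the THP acetal being inert to the base.

**Step 3**
Reactants: 5 2-(tetradec-13-yn-1-yloxy)oxane
Product: 6 tetradec-13-yn-1-ol
Conditions: TsOH·H2O (cat.), MeOH, rt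
Reagents that add atoms: none
Why: Acid-catalysed acetal exchange with methanol should release the primary alcohol under conditions that leave the terminal alkyne untouched.

**Step 4**
Reactants: 6 tetradec-13-yn-1-ol; 7 17-octadecynoic acid
Product: 9 tetradec-13-yn-1-yl octadec-17-ynoate, via O-acylisourea 8 (not isolated)
Conditions: DCC, DMAP (cat.), CH2Cl2, 0 °C to rt
Reagents that add atoms: none
Why: Steglich esterification, in which DCC turns the acid into the O-acylisourea 8 and DMAP passes the acyl group to the unhindered primary alcohol faster than the isourea can rearrange, should form the ester C1–O bond under neutral conditions that leave both terminal alkynes alone.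

**Step 5**
Reactants: 9 tetradec-13-yn-1-yl octadec-17-ynoate
Product: 11 oxacyclotritriaconta-18,20-diyn-2-one, via bis(acetatocopper) diacetylide 10 (not isolated)
Conditions: Cu(OAc)2 (10 equiv), pyridine/Et2O, 50 °C, slow syringe-pump addition of 9 (final concentration ≤ 2 mM); aqueous EDTA/dilute HCl work-up
Reagents that add atoms: none
Why: Pyridine-assisted deprotonation of each terminal alkyne at divalent copper should give the bis(copper acetylide) 10, and the two acetylide carbons, both of nucleophilic polarity, are then joined in an oxidative C(sp)–C(sp) coupling in which two divalent copper centres are reduced to monovalent copper and the C18–C19 bond is formed. The closest known reaction type is the Eglinton (Glaser-type) oxidative coupling of terminal alkynes, as applied to the macrocyclisation of ester-tethered α,ω-diynes. The single ring, the 33-membered lactone, closes end to end by this intramolecular homocoupling of the two chain termini, and a ring of this size holds the linear four-carbon diyne rod without strain. No stereocentre or double bond is created, so no stereocontrol is involved. The only selectivity needed is ring closure over intermolecular coupling, which the slow addition into a large excess of Cu(OAc)2 should secure by keeping the stationary concentration of uncoupled 9 very low; the two alkyne C–H bonds are the only acidic sites and the ester is inert to Cu(OAc)2 in pyridine, so no chemoselectivity question arises.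

**Step 6**
Reactants: 11 oxacyclotritriaconta-18,20-diyn-2-one
Product: 12 oxacyclotritriacontan-2-one (target)
Conditions: H2 (1 atm), 10% Pd/C, EtOAc/THF, rt, light excluded during handling of 11
Reagents that add atoms: none
Why: Exhaustive heterogeneous hydrogenation should saturate both triple bonds of the conjugated diyne to the four methylenes C17–C20, and since the lactone C–O bond is remote from the diyne and neither allylic nor benzylic, no hydrogenolysis should compete.

**Compound list**

1 | 12-bromododecan-1-ol | OCCCCCCCCCCCCBr | starting material
2 | 3,4-dihydro-2H-pyran | C1=COCCC1 | starting material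
3 | 2-[(12-bromododecyl)oxy]oxane (racemic THP ether) | BrCCCCCCCCCCCCOC1CCCCO1 | intermediate
4 | lithium acetylide ethylenediamine complex | [Li+].[C-]#C.NCCN | starting material
5 | 2-(tetradec-13-yn-1-yloxy)oxane (racemic THP ether) | C#CCCCCCCCCCCCCOC1CCCCO1 | intermediate
6 | tetradec-13-yn-1-ol | C#CCCCCCCCCCCCCO | intermediate
7 | 17-octadecynoic acid (octadec-17-ynoic acid) | C#CCCCCCCCCCCCCCCCC(=O)O | starting material
8 | N,N'-dicyclohexyl-O-(octadec-17-ynoyl)isourea (O-acylisourea, not isolated) | C#CCCCCCCCCCCCCCCCC(=O)OC(=NC1CCCCC1)NC1CCCCC1 | intermediate
9 | tetradec-13-yn-1-yl octadec-17-ynoate | C#CCCCCCCCCCCCCCCCC(=O)OCCCCCCCCCCCCC#C | intermediate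
10 | bis(acetatocopper) diacetylide of ester 9 (a Cu(OAc) unit of divalent copper on each alkyne terminus, pyridine ligands omitted, not isolated) | CC(=O)O[Cu]C#CCCCCCCCCCCCCCCCC(=O)OCCCCCCCCCCCCC#C[Cu]OC(C)=O | intermediate
11 | oxacyclotritriaconta-18,20-diyn-2-one | O=C1CCCCCCCCCCCCCCCC#CC#CCCCCCCCCCCCCO1 | intermediate
12 | oxacyclotritriacontan-2-one (32-dotriacontanolide) | O=C1CCCCCCCCCCCCCCCCCCCCCCCCCCCCCCCO1 | target

**Step count**

Total steps: 6. Longest linear sequence: 6 (steps 1 to 6 from 12-bromododecan-1-ol; 17-octadecynoic acid enters at step 4).

**Steps most likely to fail**

Step 5. Intermolecular oxidative coupling may overtake ring closure at any practicable dilution, so that material is drained into linear oligomers and larger rings. The diyne may also polymerise under light or heat during the long addition. The fallback closes the ring at the lactone C–O bond instead and makes the C18–C19 bond beforehand by a cross-selective coupling. It sets out from 6 (together with 7, so that 9 is bypassed). Bromination of the alkyne terminus of 6 (NBS, AgNO3 cat., acetone, rt) would give 14-bromotetradec-13-yn-1-ol F1. Cadiot–Chodkiewicz coupling of F1 with acid 7 (CuCl cat., NH2OH·HCl, aqueous EtNH2, MeOH/THF, 0 °C to rt) would give 32-hydroxydotriaconta-17,19-diynoic acid F2. Yamaguchi activation (2,4,6-trichlorobenzoyl chloride, Et3N, THF) would give the mixed 2,4,6-trichlorobenzoic anhydride F3. Slow addition of F3 to DMAP in warm toluene at high dilution should close the 33-membered lactone and bring the sequence back to the route at 11.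

Step 2. The strongly basic acetylide in DMSO may cause E2 loss of HBr from the bromide, or base-induced migration of the new terminal triple bond into the chain, which would leave an alkyne unable to couple in step 5. The fallback sets out from 3 and uses a silyl-capped acetylide. Lithium (trimethylsilyl)acetylide (trimethylsilylacetylene, n-BuLi, THF/DMPU, −78 °C to rt) would displace the bromide to give trimethyl[14-(oxan-2-yloxy)tetradec-1-yn-1-yl]silane F4. The cap removes the acidic terminal hydrogen and with it the path to isomerisation. K2CO3 in MeOH would then cleave the C–Si bond and return to the route at 5.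

Step 6. Saturation may stop short because copper or pyridine residues from step 5 poison the palladium surface, or because the poorly soluble waxy product deposits on the catalyst; either would leave olefinic macrolides that are hard to separate from the target. The fallback sets out from 11 (or from the partly reduced mixture) and delivers hydrogen without a metal surface. Diimide, generated in the flask from excess p-toluenesulfonyl hydrazide with NaOAc in refluxing DME/water, should reduce the remaining C–C multiple bonds and arrive at 12. This fallback makes no new compound (entry F0).

**Further compounds**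

F1 | step 5 | 14-bromotetradec-13-yn-1-ol | OCCCCCCCCCCCCC#CBr
F2 | step 5 | 32-hydroxydotriaconta-17,19-diynoic acid | OCCCCCCCCCCCCC#CC#CCCCCCCCCCCCCCCCC(=O)O
F3 | step 5 | 32-hydroxydotriaconta-17,19-diynoic 2,4,6-trichlorobenzoic anhydride | OCCCCCCCCCCCCC#CC#CCCCCCCCCCCCCCCCC(=O)OC(=O)c1c(Cl)cc(Cl)cc1Cl
F4 | step 2 | trimethyl[14-(oxan-2-yloxy)tetradec-1-yn-1-yl]silane | C[Si](C)(C)C#CCCCCCCCCCCCCOC1CCCCO1
F0 | step 6 | none | none
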